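(The runs were generated by integration for substances that don't exist; the scatter is artificial.)

Count the partner before reckoning any rate.

| flask | left-handed substrate | right-handed substrate | partner | protic impurity | free catalyst | remark | time |
|---|---|---|---|---|---|---|---|
| south-west | 0.80 M | 0.80 M | 1.2 M | 0.40 M | 14 mM | run made earlier |  |
| north-east | 0.80 M | 0.80 M | 1.2 M | 0.40 M | 32 mM | run made earlier |  |
| flask | 0.80 M | 0.80 M | 1.20 M | 0.400 M | 21 mM |  | 4.0 h |

| run | time / h | left-handed substrate / % | left-handed product / % |
|---|---|---|---|
| south-west | 0.333 | 43 | 9 |
| south-west | 0.667 | 38 | 12 |
| south-west | 1.50 | 30 | 23 |
| south-west | 4.00 | 18 | 31 |
| north-east | 1.00 | 24 | 25 |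
| north-east | 2.00 | 18 | 33 |
| north-east | 3.00 | 13 | 33 |
| north-east | 4.00 | 14 | 37 |

(readings scatter by 1.5 percentage points)

- free catalyst is single-handed; left-handed substrate and right-handed substrate are mirror images of each other, charged as a racemate, each of them at the stated concentration
- the reaction counts as stopped when no species that holds the left-handed substrate and right-handed substrate together changes by six tenths of a point or more over the second half of the time

* the state of affairs at 4.0 h: stopped, and by what, or still going (it is still moving / all of the left-handed substrate has reacted / no working catalyst is left / the partner has run out first / forward and back rates have come level)
* share of the left-handed substrate and right-handed substrate together used up at 4.0 h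
* left-handed product at 4.0 h, in percent of the left-handed substrate and right-handed substrate together charged

1. Bound from above. I assumed one partner per substrate turned over. The partner was then the limiting reagent, and its charge allowed 75.0% of both substrates together.

2. Tightened. I assumed that the protic impurity quenches partner one for one. That gave 50.0% as the working budget: partner charge less impurity charge, as a share of both substrates charged. Substrate held on the catalyst could add its charge, so my upper bound on the flask's conversion became 51.3%.

3. Bound from below. The south-west run had the same charges but less catalyst, and by 4.00 h it read a left-handed loss of 32.0%.

4. Tightened. I read the north-east plateau as its budget spent, at a left-handed loss of 36.0%. Scaling the south-west loss by budget over that loss gave 44.4% as my lower estimate for both substrates together; it rested on that reading of the plateau, so it was an estimate and not a strict bound. For left-handed product, I took the two runs' last readings, 31% and 37%, as the bracket.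

5. The forecast said it is still moving, with 50% used up and 34% of left-handed product, noting that “partner exhaustion cannot be excluded”. Both numbers stood inside my brackets.

6. The flask gave: it is still moving, 46.7% used up, 34.0% of left-handed product. The flask's conversion lay below my upper bound and above my lower estimate.

    partner + catalyst intermediate A → free catalyst + left-handed product (k = 4.90 /M/min)
    free catalyst + right-handed substrate ⇌ catalyst intermediate B (K = 2.00 /M, k = 14.0 /M/min)
    free catalyst + left-handed substrate ⇌ catalyst intermediate A (K = 0.540 /M, k = 6.30 /M/min)
    partner + catalyst intermediate B → free catalyst + right-handed product (k = 0.280 /M/min)
    partner + protic impurity → quenched reagent (k = 0.160 /M/min)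
    partner + free catalyst → spent catalyst (k = 0.00220 /M/min)

At 4.00 h the flask held 0.400 M of quenched reagent and 0% of protic impurity, so the impurity's share had left the partner as the budget reckoned. Conversion stood at 93.4% of the budget, with 5.3% of the partner charge remaining: still moving, on the last of its partner.

With 0.24 M of protic impurity, the same reckoning gave the neighbour flask a budget of 60.0%. Computed, it used up 54.2% by 4.00 h, which is 90.3% of that budget.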